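**Retrosynthetic overview**

1. The aryl ether bond between coumarin C4–O and the allylic CH2 of the side chain is cut last (Mitsunobu). This gives 4-hydroxy-5-methylcoumarin and the (R)-keto allylic alcohol 20.
2. The strategy rests on the contiguous carbocycle array C1(=O)–C2(CH3)2–C3(H)(side chain)–C4(=CH2). It is the C1–C4 pattern of 4,4-dimethoxy-2-methylcyclohex-2-en-1-one: carbonyl carbon, α-methyl carbon, β-carbon, ketal carbon as latent methylidene carbon.
3. Key disconnection: C3–C1′ (ring to chain) and the second C2–CH3 bond. Both are made in one flask by copper-catalysed enantioselective conjugate addition of the C5 homoallylic Grignard reagent to that enone, followed by C-methylation of the enolate.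
4. The Grignard reagent comes from but-3-yn-1-ol. Zirconium-catalysed carboalumination with hydroxymethylation fixes the E trisubstituted alkene.
5. Ring order: the carbocycle is never closed, it is the dearomatised ring of 4-methoxy-2-methylphenol (steps 1–2). The pyranone ring of the coumarin is closed onto its benzene ring in step 15, and the two halves are joined in step 16.

Key step: step 9

Remark 1: the allylic oxygen of the chain is carried as a TBDPS ether, which should survive the acidic removal of the primary TBS group (step 6) and the ketal hydrolysis (step 11).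
Remark 2: the C1 ketone of 15 is reduced before the C4 ketal is opened and is reoxidised after the olefination. In the free 1,4-dione both carbonyls are shielded by the C2 gem-dimethyl group (C1 directly, C4 through the branched C3 and the axial methyl), so a site-selective mono-methylenation cannot be relied on. The carbinol configuration is irrelevant and is left undefined.
Remark 3: the sense of induction in step 9 is set by the choice of ligand antipode and should be confirmed on the first batch.

**Route**

Step 1
Reactants: 1 4-methoxy-2-methylphenol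
Product: 2 4,4-dimethoxy-2-methylcyclohexa-2,5-dien-1-one
Conditions: PhI(OAc)2 (1.1 equiv), MeOH, 0 °C
Reagents that add atoms: methanol CO
Why: Iodine(III) oxidation of a p-methoxyphenol in methanol (oxidative dearomatisation) generates the aryloxy cation, which methanol captures at the methoxy-bearing para carbon to give the quinone monoketal; no stereocentre is formed.

Step 2
Reactants: 2 4,4-dimethoxy-2-methylcyclohexa-2,5-dien-1-one
Product: 3 4,4-dimethoxy-2-methylcyclohex-2-en-1-one
Conditions: H2 (1 atm), RhCl(PPh3)3 (5 mol%), toluene, rt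
Reagents that add atoms: none
Why: Wilkinson's catalyst hydrogenates the unhindered cis-disubstituted C5=C6 alkene of the cross-conjugated dienone much faster than the methyl-bearing trisubstituted C2=C3 alkene, and its neutral medium spares the acid-labile ketal (chemoselective homogeneous hydrogenation).

Step 3
Reactants: 4 but-3-yn-1-ol
Product: 5 (but-3-yn-1-yloxy)(tert-butyl)dimethylsilane
Conditions: TBSCl, imidazole, CH2Cl2, 0 °C to rt
Reagents that add atoms: tert-butyldimethylsilyl chloride CC(C)(C)[Si](C)(C)Cl
Why: Imidazole-mediated silylation of a primary alcohol (silyl ether formation) is routine and leaves the terminal alkyne untouched.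

Step 4
Reactants: 5 (but-3-yn-1-yloxy)(tert-butyl)dimethylsilane
Product: 8 (2E)-5-[(tert-butyldimethylsilyl)oxy]-3-methylpent-2-en-1-ol, via alkenylalane 6 (not isolated), via lithium alanate 7 (not isolated)
Conditions: Me3Al, Cp2ZrCl2 (0.25 equiv), CH2Cl2, 0 °C to rt; evaporate; n-BuLi, THF/hexane, −78 to 0 °C; (CH2O)n, rt; aq. Rochelle salt
Reagents that add atoms: trimethylaluminium C[Al](C)C; paraformaldehyde (as formaldehyde) C=O
Why: Zirconium-catalysed carboalumination (Negishi) adds methyl and aluminium syn across the terminal alkyne with aluminium on the terminal carbon, and the alkenylalanate formed with n-BuLi is hydroxymethylated by formaldehyde with retention, which fixes the E alkene geometry.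

Step 5
Reactants: 8 (2E)-5-[(tert-butyldimethylsilyl)oxy]-3-methylpent-2-en-1-ol
Product: 9 tert-butyl{[(3E)-5-[(tert-butyldiphenylsilyl)oxy]-3-methylpent-3-en-1-yl]oxy}dimethylsilane
Conditions: TBDPSCl, imidazole, DMF, rt
Reagents that add atoms: tert-butyldiphenylsilyl chloride CC(C)(C)[Si](Cl)(c1ccccc1)c1ccccc1
Why: Imidazole-mediated silylation of the primary allylic alcohol installs a silyl ether that is far more acid-stable than the TBS ether at the other terminus.

Step 6
Reactants: 9 tert-butyl{[(3E)-5-[(tert-butyldiphenylsilyl)oxy]-3-methylpent-3-en-1-yl]oxy}dimethylsilane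
Product: 10 (3E)-5-[(tert-butyldiphenylsilyl)oxy]-3-methylpent-3-en-1-ol
Conditions: PPTS (0.2 equiv), MeOH, rt
Reagents that add atoms: none
Why: Mild acid-catalysed methanolysis cleaves the less hindered primary TBS ether much faster than the TBDPS ether (selective desilylation) and does not touch the alkene geometry.

Step 7
Reactants: 10 (3E)-5-[(tert-butyldiphenylsilyl)oxy]-3-methylpent-3-en-1-ol
Product: 11 {[(2E)-5-bromo-3-methylpent-2-en-1-yl]oxy}(tert-butyl)diphenylsilane
Conditions: CBr4, PPh3, CH2Cl2, 0 °C
Reagents that add atoms: carbon tetrabromide BrC(Br)(Br)Br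
Why: The Appel reaction converts the primary alcohol into the bromide by SN2 displacement of the alkoxyphosphonium ion under neutral conditions that the silyl ether and the alkene tolerate.

Step 8
Reactants: 11 {[(2E)-5-bromo-3-methylpent-2-en-1-yl]oxy}(tert-butyl)diphenylsilane
Product: 12 {(3E)-5-[(tert-butyldiphenylsilyl)oxy]-3-methylpent-3-en-1-yl}magnesium bromide (titrated Et2O solution, used at once)
Conditions: Mg turnings (I2-activated), Et2O, rt to 35 °C
Reagents that add atoms: magnesium [Mg]
Why: Magnesium insertion into the primary C–Br bond (Grignard formation) is straightforward because the reagent has no β-leaving group and the silyl ether and trisubstituted alkene are inert.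

Step 9
Reactants: 3 4,4-dimethoxy-2-methylcyclohex-2-en-1-one; 12 {(3E)-5-[(tert-butyldiphenylsilyl)oxy]-3-methylpent-3-en-1-yl}magnesium bromide; 13 iodomethane
Product: 15 (3S)-3-[(3E)-5-[(tert-butyldiphenylsilyl)oxy]-3-methylpent-3-en-1-yl]-4,4-dimethoxy-2,2-dimethylcyclohexan-1-one, via magnesium enolate 14 (not isolated)
Conditions: CuBr·SMe2 (5 mol%), Rev-Josiphos (6 mol%, antipode giving 3S), t-BuOMe, −78 °C, slow addition of 12; then MeI (5 equiv), DMPU, −78 °C to rt
Reagents that add atoms: none
Why: Transmetalation of 12 to the chiral diphosphine–copper(I) complex gives an alkylcopper species that binds the enone as a π-complex, adds oxidatively at C3 and, after reductive elimination, has formed the C3–C1′ bond and left the magnesium enolate 14 fixed across C1–C2. Iodomethane, with DMPU as activating co-solvent, then alkylates 14 on carbon and forms the second C2–CH3 bond; no ring is closed. The closest known reaction type is the copper/ferrocenyl-diphosphine-catalysed enantioselective conjugate addition of Grignard reagents to 2-methyl cycloalkenones with alkylation of the magnesium enolate in the same flask, and cuprate additions to quinone-monoketal enones show that a β-carbon next to the ketal carbon is accessible. C3 is the only new stereocentre (C2 becomes a non-stereogenic gem-dimethyl carbon) and its configuration is controlled by the ligand, whose antipode is chosen so that the chain is delivered to the enone face that gives (3S). The step needs 1,4- over 1,2-addition, secured by the soft copper nucleophile, the slow addition of 12 at −78 °C and the inductive activation of the enone by the C4 ketal, and it needs C2- over O- or C6-methylation, secured by the regiodefined enolate, which cannot equilibrate without a proton source, and by the soft electrophile. The C4 ketal carbon carries no hydrogen and is not β to the enolate carbon, so neither methoxide elimination nor rearomatisation can intervene.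

Step 10
Reactants: 15 (3S)-3-[(3E)-5-[(tert-butyldiphenylsilyl)oxy]-3-methylpent-3-en-1-yl]-4,4-dimethoxy-2,2-dimethylcyclohexan-1-one
Product: 16 (3S)-3-[(3E)-5-[(tert-butyldiphenylsilyl)oxy]-3-methylpent-3-en-1-yl]-4,4-dimethoxy-2,2-dimethylcyclohexan-1-ol (mixture of C1 epimers)
Conditions: NaBH4, MeOH, 0 °C to rt
Reagents that add atoms: none
Why: Borohydride reduction of the only carbonyl group parks C1 as a secondary alcohol (both epimers serve, the centre is reoxidised in step 13) so that C4 is the single ketone at the olefination stage; ketal, silyl ether, alkene and C3 are not affected.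

Step 11
Reactants: 16 (3S)-3-[(3E)-5-[(tert-butyldiphenylsilyl)oxy]-3-methylpent-3-en-1-yl]-4,4-dimethoxy-2,2-dimethylcyclohexan-1-ol
Product: 17 (2S)-2-[(3E)-5-[(tert-butyldiphenylsilyl)oxy]-3-methylpent-3-en-1-yl]-4-hydroxy-3,3-dimethylcyclohexan-1-one (mixture of C4 epimers)
Conditions: PPTS (0.2 equiv), acetone/H2O (10:1), rt
Reagents that add atoms: water O
Why: Mild acid-catalysed hydrolysis of the dimethyl ketal is fast at room temperature, while the weak acid and short exposure keep the TBDPS ether intact and disfavour enolisation of the new ketone toward the hindered C2–H, so the stereocentre should be retained.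

Step 12
Reactants: 17 (2S)-2-[(3E)-5-[(tert-butyldiphenylsilyl)oxy]-3-methylpent-3-en-1-yl]-4-hydroxy-3,3-dimethylcyclohexan-1-one
Product: 18 (3R)-3-[(3E)-5-[(tert-butyldiphenylsilyl)oxy]-3-methylpent-3-en-1-yl]-2,2-dimethyl-4-methylidenecyclohexan-1-ol (mixture of C1 epimers)
Conditions: Zn, CH2Br2, TiCl4, THF (pre-formed reagent, excess); 17 in CH2Cl2, 0 °C to rt
Reagents that add atoms: dibromomethane BrCBr
Why: Takai–Lombardo methylenation uses a non-basic Zn/Ti gem-dimetallic reagent that olefinates hindered, enolisable ketones without epimerising the α-stereocentre and tolerates a free hydroxyl group; the carbonyl of 17 is the only one present, so no site selectivity is needed (the descriptor changes from S to R only through CIP priorities).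

Step 13
Reactants: 18 (3R)-3-[(3E)-5-[(tert-butyldiphenylsilyl)oxy]-3-methylpent-3-en-1-yl]-2,2-dimethyl-4-methylidenecyclohexan-1-ol
Product: 19 (3R)-3-[(3E)-5-[(tert-butyldiphenylsilyl)oxy]-3-methylpent-3-en-1-yl]-2,2-dimethyl-4-methylidenecyclohexan-1-one
Conditions: Dess–Martin periodinane, NaHCO3, CH2Cl2, 0 °C to rt
Reagents that add atoms: none
Why: Dess–Martin oxidation returns the hindered secondary alcohol to the ketone under buffered, near-neutral conditions in which the exocyclic alkene does not migrate, and the stereocentre is safe because it is not α to this ketone (C2 is quaternary).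

Step 14
Reactants: 19 (3R)-3-[(3E)-5-[(tert-butyldiphenylsilyl)oxy]-3-methylpent-3-en-1-yl]-2,2-dimethyl-4-methylidenecyclohexan-1-one
Product: 20 (3R)-3-[(3E)-5-hydroxy-3-methylpent-3-en-1-yl]-2,2-dimethyl-4-methylidenecyclohexan-1-one
Conditions: TBAF, THF, 0 °C to rt
Reagents that add atoms: none
Why: Fluoride-mediated cleavage of the Si–O bond (desilylation) frees the primary allylic alcohol; the ketone has no epimerisable α-stereocentre and the alkenes are inert.

Step 15
Reactants: 21 1-(2-hydroxy-6-methylphenyl)ethan-1-one (2′-hydroxy-6′-methylacetophenone)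
Product: 23 4-hydroxy-5-methyl-2H-chromen-2-one, via β-keto ester 22 (not isolated)
Conditions: NaH, (EtO)2CO, toluene, 110 °C; then aq. HCl
Reagents that add atoms: diethyl carbonate CCOC(=O)OCC
Why: Claisen-type C-acylation of the ketone enolate by diethyl carbonate gives the β-keto ester, whose ester is then attacked by the neighbouring phenoxide to close the pyranone ring (classical 4-hydroxycoumarin synthesis).

Step 16
Reactants: 20 (3R)-3-[(3E)-5-hydroxy-3-methylpent-3-en-1-yl]-2,2-dimethyl-4-methylidenecyclohexan-1-one; 23 4-hydroxy-5-methyl-2H-chromen-2-one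
Product: 24 4-{[(2E)-5-[(1R)-2,2-dimethyl-6-methylidene-3-oxocyclohexyl]-3-methylpent-2-en-1-yl]oxy}-5-methyl-2H-chromen-2-one (target)
Conditions: PPh3, DIAD, THF, 0 °C to rt
Reagents that add atoms: none
Why: Mitsunobu etherification: the acidic 4-hydroxycoumarin protonates the phosphine–azodicarboxylate betaine and its C4 oxygen displaces the primary allylic alkoxyphosphonium ion by direct SN2 attack, which should give the 4-O-ether without allylic transposition or change of the E geometry and leaves ketone, methylidene group and stereocentre untouched.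

**Compound list**

1 | 4-methoxy-2-methylphenol | COc1ccc(O)c(C)c1 | starting material
2 | 4,4-dimethoxy-2-methylcyclohexa-2,5-dien-1-one | COC1(OC)C=CC(=O)C(C)=C1 | intermediate
3 | 4,4-dimethoxy-2-methylcyclohex-2-en-1-one | COC1(OC)CCC(=O)C(C)=C1 | intermediate
4 | but-3-yn-1-ol | C#CCCO | starting material
5 | (but-3-yn-1-yloxy)(tert-butyl)dimethylsilane | C#CCCO[Si](C)(C)C(C)(C)C | intermediate
6 | {(1E)-4-[(tert-butyldimethylsilyl)oxy]-2-methylbut-1-en-1-yl}dimethylalane (not isolated) | CC(C)(C)[Si](C)(C)OCC/C(C)=C/[Al](C)C | intermediate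
7 | lithium butyl{(1E)-4-[(tert-butyldimethylsilyl)oxy]-2-methylbut-1-en-1-yl}dimethylaluminate (not isolated) | CC(C)(C)[Si](C)(C)OCC/C(C)=C/[Al-](C)(C)CCCC.[Li+] | intermediate
8 | (2E)-5-[(tert-butyldimethylsilyl)oxy]-3-methylpent-2-en-1-ol | CC(C)(C)[Si](C)(C)OCC/C(C)=C/CO | intermediate
9 | tert-butyl{[(3E)-5-[(tert-butyldiphenylsilyl)oxy]-3-methylpent-3-en-1-yl]oxy}dimethylsilane | CC(C)(C)[Si](C)(C)OCC/C(C)=C/CO[Si](c1ccccc1)(c1ccccc1)C(C)(C)C | intermediate
10 | (3E)-5-[(tert-butyldiphenylsilyl)oxy]-3-methylpent-3-en-1-ol | OCC/C(C)=C/CO[Si](c1ccccc1)(c1ccccc1)C(C)(C)C | intermediate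
11 | {[(2E)-5-bromo-3-methylpent-2-en-1-yl]oxy}(tert-butyl)diphenylsilane | BrCC/C(C)=C/CO[Si](c1ccccc1)(c1ccccc1)C(C)(C)C | intermediate
12 | {(3E)-5-[(tert-butyldiphenylsilyl)oxy]-3-methylpent-3-en-1-yl}magnesium bromide | Br[Mg]CC/C(C)=C/CO[Si](c1ccccc1)(c1ccccc1)C(C)(C)C | intermediate
13 | iodomethane | CI | starting material
14 | bromomagnesium enolate, {[(3S)-3-[(3E)-5-[(tert-butyldiphenylsilyl)oxy]-3-methylpent-3-en-1-yl]-4,4-dimethoxy-2-methylcyclohex-1-en-1-yl]oxy}magnesium bromide (not isolated) | COC1(OC)CCC(O[Mg]Br)=C(C)[C@@H]1CC/C(C)=C/CO[Si](c1ccccc1)(c1ccccc1)C(C)(C)C | intermediate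
15 | (3S)-3-[(3E)-5-[(tert-butyldiphenylsilyl)oxy]-3-methylpent-3-en-1-yl]-4,4-dimethoxy-2,2-dimethylcyclohexan-1-one | COC1(OC)CCC(=O)C(C)(C)[C@@H]1CC/C(C)=C/CO[Si](c1ccccc1)(c1ccccc1)C(C)(C)C | intermediate
16 | (3S)-3-[(3E)-5-[(tert-butyldiphenylsilyl)oxy]-3-methylpent-3-en-1-yl]-4,4-dimethoxy-2,2-dimethylcyclohexan-1-ol, C1 epimers | COC1(OC)CCC(O)C(C)(C)[C@@H]1CC/C(C)=C/CO[Si](c1ccccc1)(c1ccccc1)C(C)(C)C | intermediate
17 | (2S)-2-[(3E)-5-[(tert-butyldiphenylsilyl)oxy]-3-methylpent-3-en-1-yl]-4-hydroxy-3,3-dimethylcyclohexan-1-one, C4 epimers | O=C1CCC(O)C(C)(C)[C@@H]1CC/C(C)=C/CO[Si](c1ccccc1)(c1ccccc1)C(C)(C)C | intermediate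
18 | (3R)-3-[(3E)-5-[(tert-butyldiphenylsilyl)oxy]-3-methylpent-3-en-1-yl]-2,2-dimethyl-4-methylidenecyclohexan-1-ol, C1 epimers | C=C1CCC(O)C(C)(C)[C@@H]1CC/C(C)=C/CO[Si](c1ccccc1)(c1ccccc1)C(C)(C)C | intermediate
19 | (3R)-3-[(3E)-5-[(tert-butyldiphenylsilyl)oxy]-3-methylpent-3-en-1-yl]-2,2-dimethyl-4-methylidenecyclohexan-1-one | C=C1CCC(=O)C(C)(C)[C@@H]1CC/C(C)=C/CO[Si](c1ccccc1)(c1ccccc1)C(C)(C)C | intermediate
20 | (3R)-3-[(3E)-5-hydroxy-3-methylpent-3-en-1-yl]-2,2-dimethyl-4-methylidenecyclohexan-1-one | C=C1CCC(=O)C(C)(C)[C@@H]1CC/C(C)=C/CO | intermediate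
21 | 1-(2-hydroxy-6-methylphenyl)ethan-1-one | CC(=O)c1c(C)cccc1O | starting material
22 | ethyl 3-(2-hydroxy-6-methylphenyl)-3-oxopropanoate (not isolated) | CCOC(=O)CC(=O)c1c(C)cccc1O | intermediate
23 | 4-hydroxy-5-methyl-2H-chromen-2-one | Cc1cccc2oc(=O)cc(O)c12 | intermediate
24 | 4-{[(2E)-5-[(1R)-2,2-dimethyl-6-methylidene-3-oxocyclohexyl]-3-methylpent-2-en-1-yl]oxy}-5-methyl-2H-chromen-2-one | C=C1CCC(=O)C(C)(C)[C@@H]1CC/C(C)=C/COc1cc(=O)oc2cccc(C)c12 | target

**Step count**

Total: 16 steps. Longest linear sequence: 13 steps, from but-3-yn-1-ol (steps 3–14 and 16).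

**Steps most likely to fail, with fallbacks**

1. Step 9 (key step). The conjugate addition may be slow at a β-carbon that lies between the α-methyl carbon and the fully substituted ketal carbon, so that uncatalysed 1,2-addition or an unselective background reaction takes over. The crowded magnesium enolate may also be methylated incompletely and then be protonated on work-up. The fallback moves the enantioselective chain transfer to an unhindered, α-unsubstituted acceptor and brings in both methyl groups afterwards. It sets out from 12 and comes back to the route at 15.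
   - Oxidation of commercial 4-methoxyphenol with PhI(OAc)2 in MeOH, as in step 1, should give 4,4-dimethoxycyclohexa-2,5-dien-1-one F1.
   - Transmetalation of 12 with ZnCl2 (0.5 equiv) in Et2O, with removal of the magnesium halide as its dioxane complex, should give bis{(3E)-5-[(tert-butyldiphenylsilyl)oxy]-3-methylpent-3-en-1-yl}zinc F2.
   - Cu(OTf)2 with a BINOL-derived phosphoramidite ligand (toluene, −25 °C) should add F2 to F1; this reaction type is established for dialkylzincs and 4,4-dialkoxycyclohexadienones. It passes through the alkylzinc enolate F3 (not isolated) and, after aqueous work-up, should give (5S)-5-[(3E)-5-[(tert-butyldiphenylsilyl)oxy]-3-methylpent-3-en-1-yl]-4,4-dimethoxycyclohex-2-en-1-one F4, with the ligand antipode chosen accordingly.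
   - Because C4 carries no hydrogen, LDA (THF, −78 °C) can deprotonate F4 only at C6. The lithium dienolate F5 (not isolated) with MeI should give the 6-methyl enone F6 (C6 epimers).
   - A second LDA/MeI cycle (with DMPU), through the lithium dienolate F7 (not isolated), should give (5S)-5-[(3E)-5-[(tert-butyldiphenylsilyl)oxy]-3-methylpent-3-en-1-yl]-4,4-dimethoxy-6,6-dimethylcyclohex-2-en-1-one F8.
   - Hydrogenation of the disubstituted enone alkene of F8 with H2/RhCl(PPh3)3, as in step 2, leaves the trisubstituted chain alkene and returns to 15.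

2. Step 2. The hydrogenation may not stop at the mono-ene, may reduce both ring alkenes, or the ketal may lose methanol with rearomatisation if the medium turns acidic. The fallback gives up the selective reduction and re-introduces the C2=C3 alkene regioselectively. It sets out from 2 and comes back at 3.
   - Exhaustive hydrogenation of 2 (H2, Rh/Al2O3, EtOAc, trace Et3N) should give racemic 4,4-dimethoxy-2-methylcyclohexan-1-one F9.
   - Thermodynamic silylation (TMSCl, Et3N, DMF, 80 °C) should give the more substituted enol ether [(4,4-dimethoxy-2-methylcyclohex-1-en-1-yl)oxy]trimethylsilane F10.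
   - Saegusa–Ito dehydrosilylation (Pd(OAc)2, MeCN, rt) of F10 should give 3.

3. Step 12. Olefination of a ketone flanked by the branched C2 and shielded by the neighbouring gem-dimethyl group may be sluggish, the free hydroxyl may consume reagent, and slow reaction gives time for enolisation toward C2 with erosion of enantiopurity. The fallback is a two-stage Peterson olefination that sets out from 17 and comes back at 18.
   - Addition of Me3SiCH2Li/CeCl3 (THF, −78 °C, excess to allow for the hydroxyl) to the ketone, a weakly basic organocerium addition suited to enolisable hindered ketones, should give (2S)-2-[(3E)-5-[(tert-butyldiphenylsilyl)oxy]-3-methylpent-3-en-1-yl]-3,3-dimethyl-1-[(trimethylsilyl)methyl]cyclohexane-1,4-diol F11.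
   - Base-induced syn-elimination (KH, THF, 0 °C to rt) of F11 should give 18 without exposing the exocyclic alkene to acid.

**Further compounds**

F1 | step 9 | 4,4-dimethoxycyclohexa-2,5-dien-1-one | COC1(OC)C=CC(=O)C=C1
F2 | step 9 | bis{(3E)-5-[(tert-butyldiphenylsilyl)oxy]-3-methylpent-3-en-1-yl}zinc | CC(C)(C)[Si](c1ccccc1)(c1ccccc1)OC/C=C(C)/CC[Zn]CC/C(C)=C/CO[Si](c1ccccc1)(c1ccccc1)C(C)(C)C
F3 | step 9 | alkylzinc enolate of F4 (not isolated) | COC1(OC)C=CC(O[Zn]CC/C(C)=C/CO[Si](c2ccccc2)(c2ccccc2)C(C)(C)C)=C[C@@H]1CC/C(C)=C/CO[Si](c1ccccc1)(c1ccccc1)C(C)(C)C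
F4 | step 9 | (5S)-5-[(3E)-5-[(tert-butyldiphenylsilyl)oxy]-3-methylpent-3-en-1-yl]-4,4-dimethoxycyclohex-2-en-1-one | COC1(OC)C=CC(=O)C[C@@H]1CC/C(C)=C/CO[Si](c1ccccc1)(c1ccccc1)C(C)(C)C
F5 | step 9 | lithium dienolate of F4 (not isolated) | COC1(OC)C=CC(O[Li])=C[C@@H]1CC/C(C)=C/CO[Si](c1ccccc1)(c1ccccc1)C(C)(C)C
F6 | step 9 | (5S)-5-[(3E)-5-[(tert-butyldiphenylsilyl)oxy]-3-methylpent-3-en-1-yl]-4,4-dimethoxy-6-methylcyclohex-2-en-1-one, C6 epimers | COC1(OC)C=CC(=O)C(C)[C@@H]1CC/C(C)=C/CO[Si](c1ccccc1)(c1ccccc1)C(C)(C)C
F7 | step 9 | lithium dienolate of F6 (not isolated) | COC1(OC)C=CC(O[Li])=C(C)[C@@H]1CC/C(C)=C/CO[Si](c1ccccc1)(c1ccccc1)C(C)(C)C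
F8 | step 9 | (5S)-5-[(3E)-5-[(tert-butyldiphenylsilyl)oxy]-3-methylpent-3-en-1-yl]-4,4-dimethoxy-6,6-dimethylcyclohex-2-en-1-one | COC1(OC)C=CC(=O)C(C)(C)[C@@H]1CC/C(C)=C/CO[Si](c1ccccc1)(c1ccccc1)C(C)(C)C
F9 | step 2 | 4,4-dimethoxy-2-methylcyclohexan-1-one (racemic) | COC1(OC)CCC(=O)C(C)C1
F10 | step 2 | [(4,4-dimethoxy-2-methylcyclohex-1-en-1-yl)oxy]trimethylsilane | COC1(OC)CCC(O[Si](C)(C)C)=C(C)C1
F11 | step 12 | (2S)-2-[(3E)-5-[(tert-butyldiphenylsilyl)oxy]-3-methylpent-3-en-1-yl]-3,3-dimethyl-1-[(trimethylsilyl)methyl]cyclohexane-1,4-diol | C[Si](C)(C)CC1(O)CCC(O)C(C)(C)[C@@H]1CC/C(C)=C/CO[Si](c1ccccc1)(c1ccccc1)C(C)(C)C
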